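The chromone is cut at C7–C8, so that ring A is closed last on a finished 6-aryloxy-4-pyranone. The precursor holds all ring A carbons. It has a 4-methylpent-3-enyl chain on C8a, whose first CH2 is C8 and already carries prenyl, and a 3,3-dimethoxyacryloyl group on C4a (C5 ketone, C6–H, C7 ketene acetal). One equivalent of base triggers closure and loss of methanol, giving the arene in one operation. The step exploits the unsymmetrical oxygenation of ring A. The C5 ketone becomes the free hydroxyl chelated to C4=O, C7 keeps one methoxy group, and C8 is substituted from the start, so neither selective O-methylation nor C-prenylation is needed.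

Key step: step 6

Assumption: 3,3-dichloroacryloyl chloride is taken as a purchasable acid chloride (otherwise oxalyl chloride on the acid adds one operation).
Numbering remark: labels C2–C8a follow the chromone numbering of the target. Where a pyranone position is meant it is written "pyranone C6" (this atom becomes chromone C2). The target has no stereocentre.

Step 1
Reactants: 1 allyl acetoacetate; 2 prenyl bromide
Product: 3 allyl 7-methyl-3-oxooct-6-enoate
Conditions: LiN(iPr)2 (2.1 equiv), THF, −78 → −20 °C; 2, −78 → 0 °C; cold dilute aq. HCl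
Reagents that add atoms: prenyl bromide (2), CC(C)=CCBr
Why: Acetoacetate dianion γ-alkylation (Weiler alkylation), in which the terminal carbanion is the more reactive site and displaces the primary allylic bromide in SN2 fashion, while the cold conditions keep the allyl ester dianion from the anionic Carroll rearrangement.

Step 2
Reactants: 3 allyl 7-methyl-3-oxooct-6-enoate; 4 3,3-dichloroacryloyl chloride
Product: 6 allyl 6-chloro-2-(4-methylpent-3-enyl)-4-oxo-4H-pyran-3-carboxylate, via triacylmethane 5 (not isolated)
Conditions: MgCl2 (1.1 equiv), pyridine (2.2 equiv), CH2Cl2, 0 °C; 4, 0 °C → rt; then Et3N (1.2 equiv), rt; cold dilute aq. HCl wash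
Reagents that add atoms: 3,3-dichloroacryloyl chloride (4), O=C(Cl)C=C(Cl)Cl
Why: Magnesium-chelate C-acylation of a β-keto ester by an acid chloride, followed by 6-endo-trig addition–elimination of the ketone enolate oxygen on the β,β-dichlorovinyl ketone, is the acylation–cyclisation logic used for 4-oxochromene- and 4-quinolone-3-carboxylates and should close the pyranone with one chloride left on pyranone C6.

Step 3
Reactants: 6 allyl 6-chloro-2-(4-methylpent-3-enyl)-4-oxo-4H-pyran-3-carboxylate; 7 4-(tert-butyldimethylsilyloxy)phenol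
Product: 8 allyl 6-[4-(tert-butyldimethylsilyloxy)phenoxy]-2-(4-methylpent-3-enyl)-4-oxo-4H-pyran-3-carboxylate
Conditions: Et3N (1.3 equiv), DABCO (10 mol %), MeCN, 0 °C → rt
Reagents that add atoms: 4-(tert-butyldimethylsilyloxy)phenol (7), CC(C)(C)[Si](C)(C)Oc1ccc(O)cc1
Why: The chloride on pyranone C6 is a vinylogous chloroformate, so DABCO-catalysed nucleophilic vinylic substitution (addition–elimination) by the phenol should be fast under an amine base that is too mild to cleave or scramble the aryl silyl ether.

Step 4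
Reactants: 8 allyl 6-[4-(tert-butyldimethylsilyloxy)phenoxy]-2-(4-methylpent-3-enyl)-4-oxo-4H-pyran-3-carboxylate
Product: 9 6-[4-(tert-butyldimethylsilyloxy)phenoxy]-2-(4-methylpent-3-enyl)-4-oxo-4H-pyran-3-carboxylic acid
Conditions: Pd(PPh3)4 (3 mol %), HCO2H, Et3N, THF, rt; aq. citric acid
Reagents that add atoms: none
Why: In this Tsuji–Trost-type deallylation zerovalent palladium ionises the allyl ester and formate reduces the π-allyl complex to propene, so no nucleophilic amine that could displace the aryloxy group is present, and the trisubstituted alkene and the silyl ether are inert.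

Step 5
Reactants: 9 6-[4-(tert-butyldimethylsilyloxy)phenoxy]-2-(4-methylpent-3-enyl)-4-oxo-4H-pyran-3-carboxylic acid; 10 1,1-dimethoxyethene
Product: 12 6-[4-(tert-butyldimethylsilyloxy)phenoxy]-3-(3,3-dimethoxyacryloyl)-2-(4-methylpent-3-enyl)-4H-pyran-4-one, via acid chloride 11 (not isolated)
Conditions: Me2C=C(Cl)NMe2 (1.05 equiv), CH2Cl2, 0 °C; solution added to 10 (3 equiv), 2,6-lutidine (1.5 equiv), CH2Cl2, −20 °C → rt; filtration through basic alumina, used at once
Reagents that add atoms: 1,1-dimethoxyethene (10), C=C(OC)OC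
Why: The α-chloroenamine forms the acid chloride without free HCl, which spares the alkene and the silyl ether, and C-acylation of the electron-rich ketene acetal followed by proton loss to the weak hindered base is the classical entry to acylketene O,O-acetals.

Step 6
Reactants: 12 6-[4-(tert-butyldimethylsilyloxy)phenoxy]-3-(3,3-dimethoxyacryloyl)-2-(4-methylpent-3-enyl)-4H-pyran-4-one
Product: 15 2-[4-(tert-butyldimethylsilyloxy)phenoxy]-5-hydroxy-7-methoxy-8-(3-methylbut-2-enyl)-4H-chromen-4-one, via lithium trienolate 13 (not isolated), via 8H-chromene-4,5-dione 14 (not isolated)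
Conditions: LiN(SiMe3)2 (1.1 equiv, added dropwise), THF (0.02 mol/L), −78 → 0 °C; AcOH quench
Reagents that add atoms: none
Why: Proposed new method: LiN(SiMe3)2 removes a C8 proton, which is acidified through C8a=C4a by both the C4 and the C5 carbonyl, and gives trienolate 13 (C8=C8a–C4a=C5(OLi)–C6=C7). Ring A then closes by a thermal disrotatory 6π electrocyclisation, formally a 6-endo-trig vinylogous Michael addition of C8 to the acetal carbon C7; the C5 enolate expels one methoxide to give dienone 14, and that methoxide takes the remaining C8 proton, so aromatisation to the lithium C5 phenoxide drives the sequence and no free methoxide builds up. The closest known reaction types are the base-induced [3+3] aromatic annulation of α-oxoketene acetals (mostly dithioacetals) with allyl anions, which ends in the same loss of thiol or alcohol, and the γ-lithiation of 2-alkyl-4-pyranones; the intramolecular version on a pyranone O,O-acetal is new. No stereocentre remains, since the C8 centre of 14 is lost on tautomerisation. The step needs closure through carbon and not through O4, and attack at C7 and not at the aryloxy carbon C2: lithium bridging O4 and O5 turns C6=C7 towards C8 and away from O4, C2 cannot be reached within the molecule, and high dilution with a single equivalent of a hindered amide base suppresses intermolecular attack at C2 and at silicon. The 5-OH/7-OMe/8-prenyl pattern is fixed by connectivity and not by reagent selectivity.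

Step 7
Reactants: 15 2-[4-(tert-butyldimethylsilyloxy)phenoxy]-5-hydroxy-7-methoxy-8-(3-methylbut-2-enyl)-4H-chromen-4-one
Product: 16 7-O-methylepimedonin G, 5-hydroxy-2-(4-hydroxyphenoxy)-7-methoxy-8-(3-methylbut-2-enyl)-4H-chromen-4-one
Conditions: Bu4NF, AcOH (1:1), THF, 0 °C
Reagents that add atoms: none
Why: Fluoride-induced desilylation of the aryl silyl ether, kept near neutral by acetic acid so that no basic species attacks the aryloxy carbon C2, should free the 4'-hydroxyl and leave prenyl, methoxy and the chelated C5 hydroxyl untouched.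

Compound list
1 | allyl acetoacetate | CC(=O)CC(=O)OCC=C | starting material
2 | prenyl bromide (1-bromo-3-methylbut-2-ene) | CC(C)=CCBr | starting material
3 | allyl 7-methyl-3-oxooct-6-enoate | CC(C)=CCCC(=O)CC(=O)OCC=C | intermediate
4 | 3,3-dichloroacryloyl chloride | O=C(Cl)C=C(Cl)Cl | starting material
5 | allyl 2-(3,3-dichloroacryloyl)-7-methyl-3-oxooct-6-enoate (enolised triacylmethane, no fixed configuration, not isolated) | CC(C)=CCCC(=O)C(C(=O)C=C(Cl)Cl)C(=O)OCC=C | intermediate
6 | allyl 6-chloro-2-(4-methylpent-3-enyl)-4-oxo-4H-pyran-3-carboxylate | C=CCOC(=O)c1c(CCC=C(C)C)oc(Cl)cc1=O | intermediate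
7 | 4-(tert-butyldimethylsilyloxy)phenol | CC(C)(C)[Si](C)(C)Oc1ccc(O)cc1 | starting material
8 | allyl 6-[4-(tert-butyldimethylsilyloxy)phenoxy]-2-(4-methylpent-3-enyl)-4-oxo-4H-pyran-3-carboxylate | C=CCOC(=O)c1c(CCC=C(C)C)oc(Oc2ccc(O[Si](C)(C)C(C)(C)C)cc2)cc1=O | intermediate
9 | 6-[4-(tert-butyldimethylsilyloxy)phenoxy]-2-(4-methylpent-3-enyl)-4-oxo-4H-pyran-3-carboxylic acid | OC(=O)c1c(CCC=C(C)C)oc(Oc2ccc(O[Si](C)(C)C(C)(C)C)cc2)cc1=O | intermediate
10 | 1,1-dimethoxyethene | C=C(OC)OC | starting material
11 | 6-[4-(tert-butyldimethylsilyloxy)phenoxy]-2-(4-methylpent-3-enyl)-4-oxo-4H-pyran-3-carbonyl chloride (not isolated) | O=C(Cl)c1c(CCC=C(C)C)oc(Oc2ccc(O[Si](C)(C)C(C)(C)C)cc2)cc1=O | intermediate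
12 | 6-[4-(tert-butyldimethylsilyloxy)phenoxy]-3-(3,3-dimethoxyacryloyl)-2-(4-methylpent-3-enyl)-4H-pyran-4-one | COC(OC)=CC(=O)c1c(CCC=C(C)C)oc(Oc2ccc(O[Si](C)(C)C(C)(C)C)cc2)cc1=O | intermediate
13 | lithium trienolate of 12, deprotonated at C8 (O4/O5 lithium chelate, C8=C8a geometry not defined, not isolated) | [Li+].COC(OC)=CC([O-])=C1C(=O)C=C(Oc2ccc(O[Si](C)(C)C(C)(C)C)cc2)OC1=CCC=C(C)C | intermediate
14 | 2-[4-(tert-butyldimethylsilyloxy)phenoxy]-7-methoxy-8-(3-methylbut-2-enyl)-8H-chromene-4,5-dione (racemic at C8, transient, not isolated) | COC1=CC(=O)C2=C(OC(Oc3ccc(O[Si](C)(C)C(C)(C)C)cc3)=CC2=O)C1CC=C(C)C | intermediate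
15 | 2-[4-(tert-butyldimethylsilyloxy)phenoxy]-5-hydroxy-7-methoxy-8-(3-methylbut-2-enyl)-4H-chromen-4-one | COc1cc(O)c2c(=O)cc(Oc3ccc(O[Si](C)(C)C(C)(C)C)cc3)oc2c1CC=C(C)C | intermediate
16 | 7-O-methylepimedonin G | COc1cc(O)c2c(=O)cc(Oc3ccc(O)cc3)oc2c1CC=C(C)C | target

Total step count: 7
Longest linear sequence: 7 steps (1 → 3 → 6 → 8 → 9 → 12 → 15 → 16)

Steps most likely to fail

1. Step 6 (the labelled step).
- What may go wrong: closure through the C4 oxygen in place of C8. The carbanion or methoxide may add intermolecularly to C2 with loss of the aryloxy group. The ketene acetal may hydrolyse before closure, which would erase the C5/C7 differentiation. Partial loss of the silyl group would be harmless, because step 7 removes it anyway.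
- Fallback (sets out from 7, comes back at 15, known reaction types only): ring A is bought and the pyranone ring is built on it. Purchased 1-(2,6-dihydroxy-4-methoxyphenyl)ethanone F1, whose two hydroxyls are equivalent, should condense with CS2 (KOtBu, THF) to 4,5-dihydroxy-7-methoxy-2H-chromene-2-thione F2. S-methylation (MeI, K2CO3, acetone) should give 5-hydroxy-7-methoxy-2-(methylthio)-4H-chromen-4-one F3, and mCPBA (CH2Cl2) should give 5-hydroxy-7-methoxy-2-(methylsulfonyl)-4H-chromen-4-one F4. Phenol 7 then displaces methanesulfinate (K2CO3, DMF, rt) to give 2-[4-(tert-butyldimethylsilyloxy)phenoxy]-5-hydroxy-7-methoxy-4H-chromen-4-one F5. The C5 hydroxyl is alkylated with 2 (K2CO3, acetone, reflux) to 2-[4-(tert-butyldimethylsilyloxy)phenoxy]-7-methoxy-5-(3-methylbut-2-enyloxy)-4H-chromen-4-one F6. The Eu(fod)3-catalysed tandem Claisen–Cope rearrangement (PhCl, 85 °C) should then carry prenyl from O5 over C6 to C8 and deliver 15.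

2. Step 5.
- What may go wrong: chloride may demethylate the intermediate dimethoxycarbenium ion, or the acetal may hydrolyse during isolation. Both reduce C7 to an ordinary ester. Base-induced 1,4-elimination of HCl from the acid chloride through C8 is also possible.
- Fallback (sets out from 9 through its chloride 11, comes back at 12): the C5–C6 bond is made by cross-coupling with an alkynyl ether and the acetal by conjugate addition of methanol, so no dimethoxycarbenium chloride is formed. Purchased 2-chloro-1,1-dimethoxyethane F7 with LiNEt2 (3 equiv, THF, 0 °C) should give lithium methoxyacetylide F8, which Bu3SnCl converts into tributyl(methoxyethynyl)stannane F9. Stille acylation of this stannane with 11 (PdCl2(PPh3)2, toluene, rt → 50 °C) should give 6-[4-(tert-butyldimethylsilyloxy)phenoxy]-3-(3-methoxyprop-2-ynoyl)-2-(4-methylpent-3-enyl)-4H-pyran-4-one F10. Methanol (1 equiv, DABCO cat., CH2Cl2, 0 °C) should add to the push–pull triple bond at C7 to give 12.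

3. Step 2.
- What may go wrong: O-acylation, or attack at the dichlorovinyl carbon, in place of C-acylation. Closure of the strongly stabilised enolate may be sluggish. Quaternisation by pyridine or hydrolysis at pyranone C6 may occur during work-up.
- Fallback (sets out from 1, comes back at 8, replaces steps 1–3): the leaving group on pyranone C6 becomes a thioether that is inert until oxidised, and the oxidation-sensitive prenyl group is brought in afterwards. The dianion of 1 (LiN(iPr)2, 2.1 equiv, THF, −78 °C) is thiocarboxylated at the terminal carbon with CS2 and S-methylated twice (MeI) to allyl 5,5-bis(methylthio)-3-oxopent-4-enoate F11. C-acetylation (AcCl, MgCl2, pyridine, CH2Cl2) gives allyl 2-acetyl-5,5-bis(methylthio)-3-oxopent-4-enoate F12. This closes with loss of methanethiol (Et3N, MeCN, 60 °C) to allyl 2-methyl-6-(methylthio)-4-oxo-4H-pyran-3-carboxylate F13. mCPBA (CH2Cl2, 0 °C → rt; the monosubstituted allyl alkene is slow to epoxidise) gives allyl 2-methyl-6-(methylsulfonyl)-4-oxo-4H-pyran-3-carboxylate F14. Phenol 7 displaces methanesulfinate (K2CO3, MeCN) to give allyl 6-[4-(tert-butyldimethylsilyloxy)phenoxy]-2-methyl-4-oxo-4H-pyran-3-carboxylate F15. The known γ-deprotonation of a 2-methyl-4-pyranone (LiN(SiMe3)2, THF, −78 °C) followed by 2 should give 8.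

Further compounds
F1 | step 6 | 1-(2,6-dihydroxy-4-methoxyphenyl)ethanone (purchased) | COc1cc(O)c(C(C)=O)c(O)c1
F2 | step 6 | 4,5-dihydroxy-7-methoxy-2H-chromene-2-thione | COc1cc(O)c2c(O)cc(=S)oc2c1
F3 | step 6 | 5-hydroxy-7-methoxy-2-(methylthio)-4H-chromen-4-one | COc1cc(O)c2c(=O)cc(SC)oc2c1
F4 | step 6 | 5-hydroxy-7-methoxy-2-(methylsulfonyl)-4H-chromen-4-one | COc1cc(O)c2c(=O)cc(S(C)(=O)=O)oc2c1
F5 | step 6 | 2-[4-(tert-butyldimethylsilyloxy)phenoxy]-5-hydroxy-7-methoxy-4H-chromen-4-one | COc1cc(O)c2c(=O)cc(Oc3ccc(O[Si](C)(C)C(C)(C)C)cc3)oc2c1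
F6 | step 6 | 2-[4-(tert-butyldimethylsilyloxy)phenoxy]-7-methoxy-5-(3-methylbut-2-enyloxy)-4H-chromen-4-one | COc1cc(OCC=C(C)C)c2c(=O)cc(Oc3ccc(O[Si](C)(C)C(C)(C)C)cc3)oc2c1
F7 | step 5 | 2-chloro-1,1-dimethoxyethane (purchased) | COC(CCl)OC
F8 | step 5 | lithium methoxyacetylide | [Li+].[C-]#COC
F9 | step 5 | tributyl(methoxyethynyl)stannane | CCCC[Sn](CCCC)(CCCC)C#COC
F10 | step 5 | 6-[4-(tert-butyldimethylsilyloxy)phenoxy]-3-(3-methoxyprop-2-ynoyl)-2-(4-methylpent-3-enyl)-4H-pyran-4-one | COC#CC(=O)c1c(CCC=C(C)C)oc(Oc2ccc(O[Si](C)(C)C(C)(C)C)cc2)cc1=O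
F11 | step 2 | allyl 5,5-bis(methylthio)-3-oxopent-4-enoate | CSC(SC)=CC(=O)CC(=O)OCC=C
F12 | step 2 | allyl 2-acetyl-5,5-bis(methylthio)-3-oxopent-4-enoate | CSC(SC)=CC(=O)C(C(C)=O)C(=O)OCC=C
F13 | step 2 | allyl 2-methyl-6-(methylthio)-4-oxo-4H-pyran-3-carboxylate | C=CCOC(=O)c1c(C)oc(SC)cc1=O
F14 | step 2 | allyl 2-methyl-6-(methylsulfonyl)-4-oxo-4H-pyran-3-carboxylate | C=CCOC(=O)c1c(C)oc(S(C)(=O)=O)cc1=O
F15 | step 2 | allyl 6-[4-(tert-butyldimethylsilyloxy)phenoxy]-2-methyl-4-oxo-4H-pyran-3-carboxylate | C=CCOC(=O)c1c(C)oc(Oc2ccc(O[Si](C)(C)C(C)(C)C)cc2)cc1=O
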